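## Retrosynthetic overview

1. Target 13 comes from trans-opening of the allylic epoxide 11 by methanol at its allylic carbon (C–OMe bond, inversion).
2. Epoxide 11 comes from regio- and face-selective epoxidation of the unhindered cis-alkene of dienol 10; this is the second oxirane and mirrors the 4,5-epoxide of the proposed biogenesis.
3. Dienol 10 comes from enantioselective trans-opening by benzoic acid of the racemising arene oxide 8 (in equilibrium with oxepin 9), the laboratory form of benzyl benzoate 2,3-oxide; this first oxirane delivers both stereocentres in one event.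
4. Arene oxide 8 comes from epoxidation, bromination and twofold dehydrobromination of the Birch-derived diene ester 5, itself from benzoic acid 1 and benzoyl chloride 4.
5. Ring order: the carbocycle is taken intact from benzoic acid and never constructed; the oxirane of 8 is formed and opened, then the oxirane of 11 is formed and opened.

The ferrocenyl diphosphine in step 6 is defined as the antipode that gives the (5S,6S) product; both antipodes are commercially available.

## Route

Step 1
Reactants: 1 benzoic acid
Product: 2 cyclohexa-2,5-diene-1-carboxylic acid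
Conditions: Na, NH3 (l), EtOH, −78 → −33 °C; NH4Cl; aq HCl
Reagents that add atoms: none
Why: Birch reduction of the benzoate salt protonates the ipso and para carbons and gives the unconjugated 1,4-dihydro acid; no stereocentre is formed.

Step 2
Reactants: 2 cyclohexa-2,5-diene-1-carboxylic acid
Product: 3 cyclohexa-2,5-dien-1-ylmethanol
Conditions: LiAlH4, Et2O, 0 °C → rt
Reagents that add atoms: none
Why: Hydride reduction of a carboxylic acid to the primary alcohol; the skipped diene is inert to LiAlH4 and no stereocentre is formed.

Step 3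
Reactants: 3 cyclohexa-2,5-dien-1-ylmethanol; 4 benzoyl chloride
Product: 5 cyclohexa-2,5-dien-1-ylmethyl benzoate
Conditions: BzCl, pyridine, DMAP (cat.), CH2Cl2, 0 °C → rt
Reagents that add atoms: benzoyl chloride (4), O=C(Cl)c1ccccc1
Why: DMAP-catalysed nucleophilic acyl substitution installs the primary benzoate that is carried unchanged into the target.

Step 4
Reactants: 5 cyclohexa-2,5-dien-1-ylmethyl benzoate
Product: 6 (7-oxabicyclo[4.1.0]hept-3-en-2-yl)methyl benzoate (racemic cis/trans mixture)
Conditions: mCPBA (1.0 equiv), NaHCO3, CH2Cl2, 0 °C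
Reagents that add atoms: 3-chloroperoxybenzoic acid, O=C(OO)c1cccc(Cl)c1
Why: Prilezhaev epoxidation of one of two equivalent cis-alkenes (the first oxirane inductively slows the second); all stereoisomers converge in step 5, so no stereocontrol is needed.

Step 5
Reactants: 6 (7-oxabicyclo[4.1.0]hept-3-en-2-yl)methyl benzoate
Product: 8 racemic (7-oxabicyclo[4.1.0]hepta-2,4-dien-2-yl)methyl benzoate, via trans-dibromo epoxide 7 (not isolated)
Conditions: Br2 (1.0 equiv), CH2Cl2, −78 °C; then DBU (3 equiv), THF, 0 °C → rt; used at once
Reagents that add atoms: none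
Why: Vogel-type arene oxide synthesis, in which anti-bromination of the remaining alkene and twofold E2 dehydrobromination (each proton lost lies next to an oxirane carbon) give the 2,3-oxide of benzyl benzoate, whose two stereocentres are labile through the oxepin valence tautomer.

Step 6
Reactants: 8 racemic (7-oxabicyclo[4.1.0]hepta-2,4-dien-2-yl)methyl benzoate; 1 benzoic acid
Product: 10 [(5S,6S)-5-(benzoyloxy)-6-hydroxycyclohexa-1,3-dien-1-yl]methyl benzoate, via oxepin-3-ylmethyl benzoate 9 (not isolated)
Conditions: [Rh(cod)Cl]2 (2.5 mol%), Josiphos ligand 1-[2-(diphenylphosphino)ferrocenyl]ethyldi-tert-butylphosphine (6 mol%, enantiomer as required for (5S,6S)-10), PhCO2H (1.5 equiv), Et3N (1.0 equiv), THF, 0 → 25 °C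
Reagents that add atoms: benzoic acid (1), OC(=O)c1ccccc1
Why: Proposed new method: the enantiomers of 8 interconvert within seconds through the achiral oxepin 9, so a chiral monovalent-rhodium diphosphine catalyst can funnel all material through one enantiomer (dynamic kinetic asymmetric transformation); rhodium binds the unhindered C4=C5 alkene of 8 and inserts into the adjacent allylic C6–O bond, and triethylammonium benzoate captures the resulting rhodium dienyl alkoxide at C6 anti to the oxygen, which gives the trans hydroxy benzoate and sets both stereocentres (5S,6S) under buffered, non-acidic conditions that hold back NIH-type aromatisation; the closest known reaction type is the rhodium-catalysed asymmetric ring opening of oxabicyclic alkenes and vinyl epoxides by carboxylate and alcohol nucleophiles, which also gives trans-1,2 products.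

Step 7
Reactants: 10 [(5S,6S)-5-(benzoyloxy)-6-hydroxycyclohexa-1,3-dien-1-yl]methyl benzoate
Product: 11 [(1R,4S,5R,6R)-5-(benzoyloxy)-4-hydroxy-7-oxabicyclo[4.1.0]hept-2-en-3-yl]methyl benzoate
Conditions: (R,R)-[N,N'-bis(3,5-di-tert-butylsalicylidene)-1,2-cyclohexanediaminato]MnCl (5 mol%), NaOCl (aq, pH 11.3), 4-phenylpyridine N-oxide (20 mol%), CH2Cl2, 0 °C
Reagents that add atoms: sodium hypochlorite, [Na+].[O-]Cl
Why: Jacobsen–Katsuki epoxidation, in which the stepwise oxo-manganese oxidant attacks the unsubstituted diene terminus C4 of 10 (giving the more substituted allyl radical) so that the cis-disubstituted C3=C4 bond reacts in preference to the hindered trisubstituted C1=C2 bond, while the (R,R)-catalyst (sense as for indene and cyclic dienes) and the substrate (attack anti to the neighbouring benzoate) both deliver oxygen to the face syn to the hydroxyl, setting C1 and C6 of 11.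

Step 8
Reactants: 11 [(1R,4S,5R,6R)-5-(benzoyloxy)-4-hydroxy-7-oxabicyclo[4.1.0]hept-2-en-3-yl]methyl benzoate; 12 methanol
Product: 13 [(3S,4R,5R,6S)-5-(benzoyloxy)-4,6-dihydroxy-3-methoxycyclohex-1-en-1-yl]methyl benzoate
Conditions: MeOH (10 equiv), BF3·OEt2 (10 mol%), CH2Cl2, −78 → −30 °C
Reagents that add atoms: methanol (12), CO
Why: Lewis acid-catalysed SN2 alcoholysis of a vinyl epoxide, in which methanol attacks the allylic oxirane carbon C1 of 11 with inversion (trans-1,2 opening) and so sets the methoxy-bearing C3 of 13 anti to the liberated C4 hydroxyl, while the esters and the other stereocentres are untouched at low temperature.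

## Compound list

1 | benzoic acid | OC(=O)c1ccccc1 | starting material
2 | cyclohexa-2,5-diene-1-carboxylic acid | OC(=O)C1C=CCC=C1 | intermediate
3 | cyclohexa-2,5-dien-1-ylmethanol | OCC1C=CCC=C1 | intermediate
4 | benzoyl chloride | O=C(Cl)c1ccccc1 | starting material
5 | cyclohexa-2,5-dien-1-ylmethyl benzoate | O=C(OCC1C=CCC=C1)c1ccccc1 | intermediate
6 | (7-oxabicyclo[4.1.0]hept-3-en-2-yl)methyl benzoate (racemic cis/trans mixture) | O=C(OCC1C=CCC2OC12)c1ccccc1 | intermediate
7 | (3,4-dibromo-7-oxabicyclo[4.1.0]heptan-2-yl)methyl benzoate (trans-dibromide, diastereomer mixture, not isolated) | O=C(OCC1C(Br)C(Br)CC2OC12)c1ccccc1 | intermediate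
8 | (7-oxabicyclo[4.1.0]hepta-2,4-dien-2-yl)methyl benzoate (racemic, benzyl benzoate 2,3-oxide) | O=C(OCC1=CC=CC2OC12)c1ccccc1 | intermediate
9 | oxepin-3-ylmethyl benzoate (valence tautomer of 8, not isolated) | O=C(OCC1=COC=CC=C1)c1ccccc1 | intermediate
10 | [(5S,6S)-5-(benzoyloxy)-6-hydroxycyclohexa-1,3-dien-1-yl]methyl benzoate | C1=CC=C(COC(=O)c2ccccc2)[C@H](O)[C@H]1OC(=O)c1ccccc1 | intermediate
11 | [(1R,4S,5R,6R)-5-(benzoyloxy)-4-hydroxy-7-oxabicyclo[4.1.0]hept-2-en-3-yl]methyl benzoate | O1[C@@H]2C=C(COC(=O)c3ccccc3)[C@H](O)[C@@H](OC(=O)c3ccccc3)[C@H]12 | intermediate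
12 | methanol | CO | starting material
13 | [(3S,4R,5R,6S)-5-(benzoyloxy)-4,6-dihydroxy-3-methoxycyclohex-1-en-1-yl]methyl benzoate | CO[C@H]1C=C(COC(=O)c2ccccc2)[C@H](O)[C@@H](OC(=O)c2ccccc2)[C@@H]1O | target

## Step count and risks

Total step count: 8. Longest linear sequence: 8 steps (1 → 13).

Steps most likely to fail:

1. Step 6 (dynamic rhodium-catalysed opening of 8). The risks are metal- or acid-induced isomerisation of 8 to hydroxybenzyl benzoates, attack at the wrong carbon, and low ee. The fallback sets out from 3 and comes back at 10; it replaces the arene oxide by an equivalent that can neither racemise nor aromatise. Alcohol 3 is desymmetrised by hydroxyl-directed asymmetric epoxidation of one of its two enantiotopic alkenes (VO(OiPr)3, chiral bishydroxamic acid ligand, cumene hydroperoxide, toluene, 0 °C), giving the syn epoxy alcohol [(1S,2R,6R)-7-oxabicyclo[4.1.0]hept-3-en-2-yl]methanol F1. Benzoylation (BzCl, pyridine) gives [(1S,2R,6R)-7-oxabicyclo[4.1.0]hept-3-en-2-yl]methyl benzoate F2. Caesium benzoate and benzoic acid in DMF at 80 °C open the oxirane with inversion at C6, the carbon remote from the branch, giving [(1R,5S,6S)-5-(benzoyloxy)-6-hydroxycyclohex-2-en-1-yl]methyl benzoate F3. Bromine in CH2Cl2 at −78 °C gives [(5S,6S)-5-(benzoyloxy)-2,3-dibromo-6-hydroxycyclohexyl]methyl benzoate F4 (trans-dibromide), and DBU in THF removes two HBr to give 10.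

2. Step 7 (epoxidation of 10). The risks are hydroxyl-directed attack on the trisubstituted alkene, oxidation of the allylic alcohol, and the wrong face. The fallback sets out from 10 and comes back at 13, bypassing 11. Singlet oxygen (O2, hν, tetraphenylporphyrin, CH2Cl2, −30 °C) adds across the diene termini on the face of the free hydroxyl and anti to the benzoate, giving the endoperoxide [8-(benzoyloxy)-7-hydroxy-2,3-dioxabicyclo[2.2.2]oct-5-en-1-yl]methyl benzoate F5. Zn in AcOH/CH2Cl2 at 0 °C cleaves the O–O bond to the cis-1,4-diol [(1R,2R,3S,4R)-3-(benzoyloxy)-1,2,4-trihydroxycyclohex-5-en-1-yl]methyl benzoate F6, which already carries the C4 hydroxyl of the target. Camphorsulfonic acid in methanol at 0 °C ionises the tertiary allylic alcohol, and methanol is captured at the secondary allylic terminus anti to the neighbouring hydroxyl (allylic transposition), giving 13.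

3. Step 5 (arene oxide formation). The risks are incomplete or misdirected twofold elimination (vinyl bromides) and aromatisation of the labile product. The fallback sets out from 6 and comes back at 8. Wohl–Ziegler bromination of 6 (NBS, AIBN, PhCF3, 80 °C) gives the allylic bromide (5-bromo-7-oxabicyclo[4.1.0]hept-3-en-2-yl)methyl benzoate F7 together with its allylic regioisomers. All of these lose a single HBr with DBU in THF at 0 °C by 1,2- or 1,4-elimination and converge on 8, so one elimination replaces bromine addition and two eliminations.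

## Further compounds

F1 | step 6 | [(1S,2R,6R)-7-oxabicyclo[4.1.0]hept-3-en-2-yl]methanol | OC[C@@H]1[C@@H]2O[C@@H]2CC=C1
F2 | step 6 | [(1S,2R,6R)-7-oxabicyclo[4.1.0]hept-3-en-2-yl]methyl benzoate | O=C(OC[C@@H]1[C@@H]2O[C@@H]2CC=C1)c1ccccc1
F3 | step 6 | [(1R,5S,6S)-5-(benzoyloxy)-6-hydroxycyclohex-2-en-1-yl]methyl benzoate | O=C(OC[C@@H]1[C@H](O)[C@@H](OC(=O)c2ccccc2)CC=C1)c1ccccc1
F4 | step 6 | [(5S,6S)-5-(benzoyloxy)-2,3-dibromo-6-hydroxycyclohexyl]methyl benzoate (trans-dibromide, C1 as in F3) | O=C(OC[C@@H]1[C@H](O)[C@@H](OC(=O)c2ccccc2)CC(Br)C1Br)c1ccccc1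
F5 | step 7 | [8-(benzoyloxy)-7-hydroxy-2,3-dioxabicyclo[2.2.2]oct-5-en-1-yl]methyl benzoate (peroxide bridge syn to the hydroxyl, anti to the benzoate) | C1=C[C@]2(COC(=O)c3ccccc3)OO[C@H]1[C@H](OC(=O)c3ccccc3)[C@H]2O
F6 | step 7 | [(1R,2R,3S,4R)-3-(benzoyloxy)-1,2,4-trihydroxycyclohex-5-en-1-yl]methyl benzoate | C1=C[C@@](O)(COC(=O)c2ccccc2)[C@H](O)[C@@H](OC(=O)c2ccccc2)[C@@H]1O
F7 | step 5 | (5-bromo-7-oxabicyclo[4.1.0]hept-3-en-2-yl)methyl benzoate (racemic, diastereomer mixture) | O=C(OCC1C=CC(Br)C2OC12)c1ccccc1
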